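**Retrosynthetic overview**

1. Target 31 ⇐ 30 ⇐ 29 (late desilylation, C6 ketone reduction, C7–O acylation) ⇐ hydroxy-diketone 23 ⇐ tricyclic enol acetal 22; ring A of 22 ⇐ enynal 20 (aldehyde oxygen onto the alkyne, then hydride at C1).
2. Key disconnection of ring B (in 18): dienone ⇐ acylketene 17 ⇐ diazo keto ester 16. A Wolff 1,2-shift of the alkenyl carbon C4a makes C4a–C8a, and 6π closure of the resulting dienylketene makes C8–C7.
3. Enabling feature: in ring B the C8 ketone lies between the C8a=C4a double bond and the quaternary, O-bearing C7, and C6 is oxygenated. At the C6-ketone level ring B is a 6-oxy-6-methylcyclohexa-2,4-dienone, the retron of a dienylketene electrocyclisation that cannot aromatise.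
4. O6 and O7 are tied before the key step in a temporary 1,3-dioxole (pivalaldehyde acetal from (R)-lactic acid); its acetal carbon relays the lactate configuration to C7 and is hydrolysed off after ring A is built.
5. 16 ⇐ (Z)-enoate 14 ⇐ iodide 9 + pentenyne unit (from 11) ⇐ ynoate 7 ⇐ phosphate 5 ⇐ 3. Ring order: dioxole (temporary), ring B (step 9), ring A (step 12), dioxolane cleaved (step 13).

Key step: step 9

Remark: locants (O2, C1–C8a) follow the 1H-isochromene numbering of the target; 23 and 29 are drawn as C6-keto tautomers although the C5–C6 enol may dominate.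

**Route**

Step 1
Reactants: 1 (R)-lactic acid; 2 pivalaldehyde
Product: 3 (2R,5R)-2-tert-butyl-5-methyl-1,3-dioxolan-4-one
Conditions: TsOH·H2O (cat.), H2SO4 (cat.), pentane, reflux, Dean–Stark; recrystallisation (Et2O/pentane, −78 °C)
Reagents that add atoms: none
Why: Acid-catalysed acetalisation of an α-hydroxy acid under thermodynamic control should favour the cis dioxolanone, so the new acetal stereocentre (2R) is set by the lactate centre and the single diastereomer is secured by crystallisation.

Step 2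
Reactants: 3
Product: 5 (2R)-2-tert-butyl-5-methyl-1,3-dioxol-4-yl diphenyl phosphate, via lithium enolate 4 (not isolated)
Conditions: LiN(i-Pr)2, THF/DMPU, −78 °C; then (PhO)2P(O)Cl, −78 → 0 °C
Reagents that add atoms: diphenyl phosphorochloridate, O=P(Cl)(Oc1ccccc1)Oc1ccccc1; lithium diisopropylamide, [Li]N(C(C)C)C(C)C (lithium of 4 only)
Why: O-phosphorylation of a lactone enolate to a ketene acetal phosphate is expected with the hard chlorophosphate; the lactate carbon becomes trigonal while the acetal carbon keeps the stereochemical information (self-regeneration of stereocentres).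

Step 3
Reactants: 5; 6 methyl propiolate
Product: 7 methyl 3-[(2R)-2-tert-butyl-5-methyl-1,3-dioxol-4-yl]prop-2-ynoate
Conditions: PdCl2(PPh3)2 (5 mol %), CuI (10 mol %), K2CO3, THF, 50 °C
Reagents that add atoms: none
Why: Sonogashira coupling of an enol phosphate should work because ketene acetal phosphates add oxidatively to zerovalent palladium like enol triflates, and the carbonate base avoids amine addition to the propiolate.

Step 4
Reactants: 7
Product: 9 methyl (2E)-3-[(2R)-2-tert-butyl-5-methyl-1,3-dioxol-4-yl]-2-iodoprop-2-enoate, via vinylstannane 8 (not isolated)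
Conditions: Bu3SnH, Pd(PPh3)4 (2 mol %), THF, 0 °C; then I2, 0 °C
Reagents that add atoms: iodine, II; tributyltin hydride, CCCC[SnH](CCCC)CCCC (tin of 8 only)
Why: Palladium-catalysed hydrostannation of an alkynoate is a syn addition that puts tin on the carbon next to the ester, and iododestannylation with retention should fix the geometry in which the dioxole is cis to the ester carbon.

Step 5
Reactants: 10 (E)-but-2-enal
Product: 11 (3E)-1,1-dibromopenta-1,3-diene
Conditions: CBr4, PPh3, CH2Cl2, 0 °C
Reagents that add atoms: tetrabromomethane, BrC(Br)(Br)Br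
Why: Ramirez dibromo-olefination of the aldehyde (first stage of the Corey–Fuchs sequence) should leave the E-propenyl unit untouched.

Step 6
Reactants: 9; 11
Product: 14 methyl (2Z,5E)-2-{[(2R)-2-tert-butyl-5-methyl-1,3-dioxol-4-yl]methylidene}hept-5-en-3-ynoate, via lithium acetylide 12 (not isolated), via alkynylzinc bromide 13 (not isolated)
Conditions: 11, n-BuLi (2.0 equiv), THF, −78 °C; ZnBr2, −78 → 0 °C; then 9, Pd(PPh3)4 (5 mol %), THF, 23 °C
Reagents that add atoms: n-butyllithium, [Li]CCCC (lithium of 12 only); zinc bromide, Br[Zn]Br (zinc and bromine of 13 only)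
Why: Fritsch–Buttenberg–Wiechell rearrangement of the lithiated dibromoalkene should give the enynyl anion, and Negishi alkynylation of the vinyl iodide proceeds with retention, so the dioxole stays cis to the ester carbon.

Step 7
Reactants: 14
Product: 15 methyl (4Z,7E)-4-{[(2R)-2-tert-butyl-5-methyl-1,3-dioxol-4-yl]methylidene}-3-oxonon-7-en-5-ynoate
Conditions: MeOAc, LiN(i-Pr)2 (3 equiv), THF, −78 °C; then 14, −78 → −40 °C; aq. NH4Cl
Reagents that add atoms: methyl acetate, CC(=O)OC
Why: Crossed Claisen condensation of a non-enolisable ester with excess lithium ester enolate should stop at the β-keto ester, which is protected as its enolate; conjugate addition is disfavoured at the donor-substituted β-carbon.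

Step 8
Reactants: 15
Product: 16 methyl (4Z,7E)-4-{[(2R)-2-tert-butyl-5-methyl-1,3-dioxol-4-yl]methylidene}-2-diazo-3-oxonon-7-en-5-ynoate
Conditions: 4-acetamidobenzenesulfonyl azide, Et3N, MeCN, 0 → 23 °C
Reagents that add atoms: 4-acetamidobenzenesulfonyl azide, CC(=O)Nc1ccc(cc1)S(=O)(=O)N=[N+]=[N-]
Why: Regitz diazo transfer to the doubly activated methylene of a β-keto ester is reliable under mild base and touches neither the acetal nor the dienyne.

Step 9
Reactants: 16
Product: 18 methyl (2S,3aR)-2-tert-butyl-3a-methyl-4-oxo-6-[(3E)-pent-3-en-1-yn-1-yl]-3a,4-dihydro-2H-1,3-benzodioxole-5-carboxylate, via acylketene 17 (not isolated)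
Conditions: PhMe (0.005 M), 130 °C, sealed tube
Reagents that add atoms: none
Why: Thermolysis of the 2-diazo-1,3-dicarbonyl unit should trigger a Wolff rearrangement in which the alkenyl carbon C4a migrates, with retention of its double-bond geometry, from the ketone carbon (future C8) to the diazo carbon (C8a); this forms C4a–C8a and turns C8 into the carbon of acylketene 17. Because C8a and the dioxole are cis on the C4a=C5 bond, the dienylketene should then close ring B by a thermal disrotatory 6π electrocyclisation that joins C8 to the methyl-bearing dioxole carbon C7. The closest known reaction type is the Wolff rearrangement/dienylketene electrocyclisation used in aromatic annulations of unsaturated diazo ketones, and the ring closure is the thermal reverse of the photochemical opening of 6-acyloxy-6-methylcyclohexa-2,4-dienones. As C7 carries methyl and oxygen but no hydrogen, the product cannot tautomerise to a phenol and is held as the dienone with the C8 ketone, the C8a=C4a double bond and the quaternary C7 in place. The only stereocentre of 16 is the acetal carbon, whose tert-butyl group shields one face of the planar dioxole, so the ketene carbon should add to C7 anti to tert-butyl, as electrophiles add to the enolate of 3; in the (R)-lactic acid series this gives 7R. The step needs the Z geometry secured in steps 4 and 6 and high dilution against ketene dimerisation, and the ester on C8a leaves no hydrogen that could shift to the carbene carbon.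

Step 10
Reactants: 18
Product: 19 (2S,3aS,4RS)-2-tert-butyl-5-(hydroxymethyl)-3a-methyl-6-[(3E)-pent-3-en-1-yn-1-yl]-3a,4-dihydro-2H-1,3-benzodioxol-4-ol
Conditions: i-Bu2AlH (5 equiv), CH2Cl2, −78 °C; aq. potassium sodium tartrate
Reagents that add atoms: none
Why: Aluminium hydride 1,2-reduction should take the ester to the primary alcohol (future C1) and the ketone to the carbinol; the new C4 carbinol centre is formed without control and is erased in step 11.

Step 11
Reactants: 19
Product: 20 (2S,3aR)-2-tert-butyl-3a-methyl-4-oxo-6-[(3E)-pent-3-en-1-yn-1-yl]-3a,4-dihydro-2H-1,3-benzodioxole-5-carbaldehyde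
Conditions: MnO2 (activated, excess), CH2Cl2, 23 °C
Reagents that add atoms: none
Why: Both hydroxyl groups are allylic, so manganese dioxide oxidation should return the C8 ketone and deliver the C1 aldehyde under neutral conditions that spare the enol acetal.

Step 12
Reactants: 20
Product: 22 (2S,3aR)-2-tert-butyl-3a-methyl-7-[(1E)-prop-1-en-1-yl]-3a,5-dihydro-4H-[1,3]dioxolo[4,5-g]isochromen-4-one, via pyrylium triflate 21 (not isolated)
Conditions: AgOTf (10 mol %), Hantzsch ester (1.2 equiv), 4 Å molecular sieves, ClCH2CH2Cl, 23 °C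
Reagents that add atoms: silver trifluoromethanesulfonate, [Ag+].[O-]S(=O)(=O)C(F)(F)F (counter-ion of 21 only)
Why: Silver-catalysed 6-endo-dig attack of the aldehyde oxygen on the neighbouring alkyne (known for ortho-alkynyl aryl aldehydes and ketones) should give the aromatic pyrylium, and hydride transfer from the Hantzsch ester to the unsubstituted C1 then gives the 1H-isochromene-type ring A; the C8 ketone oxygen is held away from the alkyne by its 1,3-placement on ring B.

Step 13
Reactants: 22
Product: 23 (7R)-7-hydroxy-7-methyl-3-[(1E)-prop-1-en-1-yl]-5,7-dihydro-1H-isochromene-6,8-dione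
Conditions: 1 M HCl, THF, 23 °C
Reagents that add atoms: water, O
Why: Acid hydrolysis of the vinylogous-ester enol acetal should release pivalaldehyde irreversibly and unveil the C6 ketone and the tertiary C7 hydroxyl, whereas any opening of the ring A enol ether is reversible; the quaternary C7 cannot epimerise.

Step 14
Reactants: 24 2,4-dihydroxy-6-methylbenzaldehyde
Product: 25 2-hydroxy-6-methyl-4-[(triisopropylsilyl)oxy]benzaldehyde
Conditions: i-Pr3SiCl, imidazole, DMF, 0 °C
Reagents that add atoms: chlorotriisopropylsilane, CC(C)[Si](Cl)(C(C)C)C(C)C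
Why: Silylation should occur at the para hydroxyl because the ortho hydroxyl is hydrogen-bonded to the aldehyde and more hindered.

Step 15
Reactants: 25
Product: 26 2-methoxy-6-methyl-4-[(triisopropylsilyl)oxy]benzaldehyde
Conditions: MeI, K2CO3, acetone, 50 °C
Reagents that add atoms: iodomethane, CI
Why: Williamson methylation of the remaining phenol is standard, and the bulky triisopropylsilyl aryl ether should survive carbonate in acetone.

Step 16
Reactants: 26
Product: 27 2-methoxy-6-methyl-4-[(triisopropylsilyl)oxy]benzoic acid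
Conditions: NaClO2, NaH2PO4, 2-methylbut-2-ene, t-BuOH/H2O, 23 °C
Reagents that add atoms: sodium chlorite, [Na+].[O-]Cl=O
Why: Pinnick oxidation converts hindered aryl aldehydes to acids at pH about 4, and the alkene scavenger removes hypochlorous acid before it can chlorinate the electron-rich ring.

Step 17
Reactants: 23; 27
Product: 29 (7R)-7-methyl-6,8-dioxo-3-[(1E)-prop-1-en-1-yl]-5,6,7,8-tetrahydro-1H-isochromen-7-yl 2-methoxy-6-methyl-4-[(triisopropylsilyl)oxy]benzoate, via acid chloride 28 (not isolated)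
Conditions: 27, 1-chloro-N,N,2-trimethylprop-1-en-1-amine, CH2Cl2, 0 → 23 °C; then 23, Et3N, DMAP, CH2Cl2, 0 → 40 °C; MeOH/aq. NaHCO3 work-up
Reagents that add atoms: 1-chloro-N,N,2-trimethylprop-1-en-1-amine, CC(C)=C(Cl)N(C)C (chlorine of 28 only)
Why: DMAP-mediated acylation of the tertiary α-ketol flanked by two trigonal carbons follows the 7-O-acylation of azaphilone-type alcohols; an O6 enol ester formed first is an activated acyl donor that should pass the aroyl group to the adjacent C7 oxygen or be cleaved in the work-up.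

Step 18
Reactants: 29
Product: 30 (6S,7R)-6-hydroxy-7-methyl-8-oxo-3-[(1E)-prop-1-en-1-yl]-5,6,7,8-tetrahydro-1H-isochromen-7-yl 2-methoxy-6-methyl-4-[(triisopropylsilyl)oxy]benzoate
Conditions: RuCl(p-cymene)[(S,S)-TsDPEN] (2 mol %), HCO2H/Et3N (5:2), CH2Cl2, 23 °C
Reagents that add atoms: none
Why: Noyori–Ikariya transfer hydrogenation reduces the keto tautomer of enolisable 1,3-dicarbonyl-type ketones under buffered acid and leaves the vinylogous-ester C8 carbonyl and the alkenes; the new C6 centre is set by the catalyst, the (S,S) ligand being expected to give 6S if the ester-bearing C7 side takes the aryl position of the standard model (the (R,R) antipode serves if the sense proves opposite).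

Step 19
Reactants: 30
Product: 31 (6S,7R)-6-hydroxy-7-methyl-8-oxo-3-[(1E)-prop-1-en-1-yl]-5,6,7,8-tetrahydro-1H-isochromen-7-yl 4-hydroxy-2-methoxy-6-methylbenzoate
Conditions: Bu4NF, AcOH (1:1), THF, 0 °C
Reagents that add atoms: none
Why: Buffered fluoride should cleave the aryl silyl ether quickly while the near-neutral medium avoids acyl migration and retro-aldol opening of the β-hydroxy ketone.

**Compound list**

1 | (R)-lactic acid | C[C@@H](O)C(=O)O | starting material
2 | pivalaldehyde (2,2-dimethylpropanal) | CC(C)(C)C=O | starting material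
3 | (2R,5R)-2-tert-butyl-5-methyl-1,3-dioxolan-4-one (cis) | C[C@H]1O[C@@H](C(C)(C)C)OC1=O | intermediate
4 | lithium (2R)-2-tert-butyl-5-methyl-1,3-dioxol-4-olate (lithium enolate of 3) | [Li]OC1=C(C)O[C@@H](C(C)(C)C)O1 | intermediate
5 | (2R)-2-tert-butyl-5-methyl-1,3-dioxol-4-yl diphenyl phosphate | O=P(Oc1ccccc1)(Oc1ccccc1)OC1=C(C)O[C@@H](C(C)(C)C)O1 | intermediate
6 | methyl propiolate (methyl prop-2-ynoate) | C#CC(=O)OC | starting material
7 | methyl 3-[(2R)-2-tert-butyl-5-methyl-1,3-dioxol-4-yl]prop-2-ynoate | COC(=O)C#CC1=C(C)O[C@@H](C(C)(C)C)O1 | intermediate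
8 | methyl (2E)-3-[(2R)-2-tert-butyl-5-methyl-1,3-dioxol-4-yl]-2-(tributylstannyl)prop-2-enoate | COC(=O)/C([Sn](CCCC)(CCCC)CCCC)=C\C1=C(C)O[C@@H](C(C)(C)C)O1 | intermediate
9 | methyl (2E)-3-[(2R)-2-tert-butyl-5-methyl-1,3-dioxol-4-yl]-2-iodoprop-2-enoate (dioxolyl cis to the ester) | COC(=O)/C(I)=C\C1=C(C)O[C@@H](C(C)(C)C)O1 | intermediate
10 | (E)-but-2-enal (crotonaldehyde) | C/C=C/C=O | starting material
11 | (3E)-1,1-dibromopenta-1,3-diene | C/C=C/C=C(Br)Br | intermediate
12 | lithium (3E)-pent-3-en-1-yn-1-ide | C/C=C/C#C[Li] | intermediate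
13 | bromo[(3E)-pent-3-en-1-yn-1-yl]zinc | C/C=C/C#C[Zn]Br | intermediate
14 | methyl (2Z,5E)-2-{[(2R)-2-tert-butyl-5-methyl-1,3-dioxol-4-yl]methylidene}hept-5-en-3-ynoate | COC(=O)/C(C#C/C=C/C)=C\C1=C(C)O[C@@H](C(C)(C)C)O1 | intermediate
15 | methyl (4Z,7E)-4-{[(2R)-2-tert-butyl-5-methyl-1,3-dioxol-4-yl]methylidene}-3-oxonon-7-en-5-ynoate | COC(=O)CC(=O)/C(C#C/C=C/C)=C\C1=C(C)O[C@@H](C(C)(C)C)O1 | intermediate
16 | methyl (4Z,7E)-4-{[(2R)-2-tert-butyl-5-methyl-1,3-dioxol-4-yl]methylidene}-2-diazo-3-oxonon-7-en-5-ynoate | COC(=O)C(=[N+]=[N-])C(=O)/C(C#C/C=C/C)=C\C1=C(C)O[C@@H](C(C)(C)C)O1 | intermediate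
17 | methyl (3Z,6E)-3-{[(2R)-2-tert-butyl-5-methyl-1,3-dioxol-4-yl]methylidene}-2-(oxomethylidene)oct-6-en-4-ynoate (acylketene) | COC(=O)C(=C=O)/C(C#C/C=C/C)=C\C1=C(C)O[C@@H](C(C)(C)C)O1 | intermediate
18 | methyl (2S,3aR)-2-tert-butyl-3a-methyl-4-oxo-6-[(3E)-pent-3-en-1-yn-1-yl]-3a,4-dihydro-2H-1,3-benzodioxole-5-carboxylate (tert-butyl cis to the angular methyl) | COC(=O)C1=C(C#C/C=C/C)C=C2O[C@H](C(C)(C)C)O[C@@]2(C)C1=O | intermediate
19 | (2S,3aS,4RS)-2-tert-butyl-5-(hydroxymethyl)-3a-methyl-6-[(3E)-pent-3-en-1-yn-1-yl]-3a,4-dihydro-2H-1,3-benzodioxol-4-ol (C4 epimers) | OCC1=C(C#C/C=C/C)C=C2O[C@H](C(C)(C)C)O[C@@]2(C)C1O | intermediate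
20 | (2S,3aR)-2-tert-butyl-3a-methyl-4-oxo-6-[(3E)-pent-3-en-1-yn-1-yl]-3a,4-dihydro-2H-1,3-benzodioxole-5-carbaldehyde | O=CC1=C(C#C/C=C/C)C=C2O[C@H](C(C)(C)C)O[C@@]2(C)C1=O | intermediate
21 | (2S,3aR)-2-tert-butyl-3a-methyl-4-oxo-7-[(1E)-prop-1-en-1-yl]-3a,4-dihydro-2H-[1,3]dioxolo[4,5-g]isochromen-6-ium trifluoromethanesulfonate | C/C=C/C1=CC2=C(C=[O+]1)C(=O)[C@]3(C)O[C@@H](C(C)(C)C)OC3=C2.[O-]S(=O)(=O)C(F)(F)F | intermediate
22 | (2S,3aR)-2-tert-butyl-3a-methyl-7-[(1E)-prop-1-en-1-yl]-3a,5-dihydro-4H-[1,3]dioxolo[4,5-g]isochromen-4-one (target core with O6-enol and O7 bridged by the pivalaldehyde acetal) | C/C=C/C1=CC2=C(CO1)C(=O)[C@]3(C)O[C@@H](C(C)(C)C)OC3=C2 | intermediate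
23 | (7R)-7-hydroxy-7-methyl-3-[(1E)-prop-1-en-1-yl]-5,7-dihydro-1H-isochromene-6,8-dione | C/C=C/C1=CC2=C(CO1)C(=O)[C@](C)(O)C(=O)C2 | intermediate
24 | 2,4-dihydroxy-6-methylbenzaldehyde | Cc1cc(O)cc(O)c1C=O | starting material
25 | 2-hydroxy-6-methyl-4-[(triisopropylsilyl)oxy]benzaldehyde | Cc1cc(O[Si](C(C)C)(C(C)C)C(C)C)cc(O)c1C=O | intermediate
26 | 2-methoxy-6-methyl-4-[(triisopropylsilyl)oxy]benzaldehyde | Cc1cc(O[Si](C(C)C)(C(C)C)C(C)C)cc(OC)c1C=O | intermediate
27 | 2-methoxy-6-methyl-4-[(triisopropylsilyl)oxy]benzoic acid | Cc1cc(O[Si](C(C)C)(C(C)C)C(C)C)cc(OC)c1C(=O)O | intermediate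
28 | 2-methoxy-6-methyl-4-[(triisopropylsilyl)oxy]benzoyl chloride | Cc1cc(O[Si](C(C)C)(C(C)C)C(C)C)cc(OC)c1C(=O)Cl | intermediate
29 | (7R)-7-methyl-6,8-dioxo-3-[(1E)-prop-1-en-1-yl]-5,6,7,8-tetrahydro-1H-isochromen-7-yl 2-methoxy-6-methyl-4-[(triisopropylsilyl)oxy]benzoate | C/C=C/C1=CC2=C(CO1)C(=O)[C@](C)(OC(=O)c1c(C)cc(O[Si](C(C)C)(C(C)C)C(C)C)cc1OC)C(=O)C2 | intermediate
30 | (6S,7R)-6-hydroxy-7-methyl-8-oxo-3-[(1E)-prop-1-en-1-yl]-5,6,7,8-tetrahydro-1H-isochromen-7-yl 2-methoxy-6-methyl-4-[(triisopropylsilyl)oxy]benzoate | C/C=C/C1=CC2=C(CO1)C(=O)[C@](C)(OC(=O)c1c(C)cc(O[Si](C(C)C)(C(C)C)C(C)C)cc1OC)[C@@H](O)C2 | intermediate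
31 | (6S,7R)-6-hydroxy-7-methyl-8-oxo-3-[(1E)-prop-1-en-1-yl]-5,6,7,8-tetrahydro-1H-isochromen-7-yl 4-hydroxy-2-methoxy-6-methylbenzoate | C/C=C/C1=CC2=C(CO1)C(=O)[C@](C)(OC(=O)c1c(C)cc(O)cc1OC)[C@@H](O)C2 | target

**Step count and risks**

Total step count: 19. Longest linear sequence: 15 steps (steps 1–4, 6–13, 17–19).

Step 9 (key step). The diazo compound may be lost to carbene pathways at 130 °C (addition to the enyne, dimerisation), or the acylketene may oligomerise before it reaches the reactive conformation. The fallback separates rearrangement from ring closure; it sets out from 16 and comes back at 18. Irradiation of 16 (350 nm, MeOH, −20 °C) should give the Wolff ketene at low temperature, trapped by methanol as the malonate diester F1. One of its two equivalent esters would be saponified (KOH, 1 equiv, MeOH/THF, 0 °C) to the malonic half-ester F2, which 1-chloro-N,N,2-trimethylprop-1-en-1-amine converts to the half-ester acid chloride F3. Et3N in PhMe (0 → 60 °C) should then regenerate acylketene 17 by dehydrochlorination, without any carbene, and its electrocyclisation gives 18. The alkene geometry of F1 would have to be checked after the photolysis.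

Step 17. Enolisation at C5/C6 may divert the acyl chloride to the O6 enol ester, which may neither transfer the hindered aroyl group to O7 nor cleave cleanly. The fallback masks the enol first; it sets out from 23 and comes back at 29. t-BuMe2SiCl and imidazole (DMF, 0 °C) should silylate only the acidic enol oxygen to give the silyl dienol ether F4, whose ring B then resembles an azaphilone with a free tertiary hydroxyl. Acylation with 28 (Et3N, DMAP, CH2Cl2, 40 °C) would give the silyl dienol ether ester F5, and AcOH/H2O/THF (23 °C) should hydrolyse the enol silyl ether, but not the aryl silyl ether, to 29.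

Step 18. Facial selectivity in the hydride transfer may be poor, or the substrate may override the catalyst (attack anti to the C7 acyloxy group would give the cis isomer). The fallback sets C6 by hydroxyl-directed delivery before the ester is made; it sets out from 23 and comes back at 31. Me4NBH(OAc)3 (AcOH/MeCN, −30 °C) should deliver hydride to C6 from the face of the C7 hydroxyl and give the trans diol F6. Et3SiOTf and 2,6-lutidine (CH2Cl2, −78 °C) would protect the secondary hydroxyl as the triethylsilyl ether F7. LiN(SiMe3)2 then 28 (THF, −78 °C) would acylate the tertiary alkoxide to the bis-silyl ester F8, with silyl migration to O7 as the point to watch. HF·pyridine (THF, 0 °C) removes both silyl groups to give 31.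

Further compounds
F1 | step 9 | dimethyl 2-{(1E,5E)-1-[(2R)-2-tert-butyl-5-methyl-1,3-dioxol-4-yl]hepta-1,5-dien-3-yn-2-yl}propanedioate (dioxolyl cis to the malonyl carbon) | COC(=O)C(C(=O)OC)/C(C#C/C=C/C)=C\C1=C(C)O[C@@H](C(C)(C)C)O1
F2 | step 9 | 2-{(1E,5E)-1-[(2R)-2-tert-butyl-5-methyl-1,3-dioxol-4-yl]hepta-1,5-dien-3-yn-2-yl}-3-methoxy-3-oxopropanoic acid | OC(=O)C(C(=O)OC)/C(C#C/C=C/C)=C\C1=C(C)O[C@@H](C(C)(C)C)O1
F3 | step 9 | methyl 2-{(1E,5E)-1-[(2R)-2-tert-butyl-5-methyl-1,3-dioxol-4-yl]hepta-1,5-dien-3-yn-2-yl}-3-chloro-3-oxopropanoate | ClC(=O)C(C(=O)OC)/C(C#C/C=C/C)=C\C1=C(C)O[C@@H](C(C)(C)C)O1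
F4 | step 17 | (7R)-6-[(tert-butyldimethylsilyl)oxy]-7-hydroxy-7-methyl-3-[(1E)-prop-1-en-1-yl]-1H-isochromen-8(7H)-one | C/C=C/C1=CC2=C(CO1)C(=O)[C@](C)(O)C(O[Si](C)(C)C(C)(C)C)=C2
F5 | step 17 | (7R)-6-[(tert-butyldimethylsilyl)oxy]-7-methyl-8-oxo-3-[(1E)-prop-1-en-1-yl]-7,8-dihydro-1H-isochromen-7-yl 2-methoxy-6-methyl-4-[(triisopropylsilyl)oxy]benzoate | C/C=C/C1=CC2=C(CO1)C(=O)[C@](C)(OC(=O)c1c(C)cc(O[Si](C(C)C)(C(C)C)C(C)C)cc1OC)C(O[Si](C)(C)C(C)(C)C)=C2
F6 | step 18 | (6S,7R)-6,7-dihydroxy-7-methyl-3-[(1E)-prop-1-en-1-yl]-5,6,7,8-tetrahydro-1H-isochromen-8-one | C/C=C/C1=CC2=C(CO1)C(=O)[C@](C)(O)[C@@H](O)C2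
F7 | step 18 | (6S,7R)-7-hydroxy-7-methyl-3-[(1E)-prop-1-en-1-yl]-6-[(triethylsilyl)oxy]-5,6,7,8-tetrahydro-1H-isochromen-8-one | C/C=C/C1=CC2=C(CO1)C(=O)[C@](C)(O)[C@@H](O[Si](CC)(CC)CC)C2
F8 | step 18 | (6S,7R)-7-methyl-8-oxo-3-[(1E)-prop-1-en-1-yl]-6-[(triethylsilyl)oxy]-5,6,7,8-tetrahydro-1H-isochromen-7-yl 2-methoxy-6-methyl-4-[(triisopropylsilyl)oxy]benzoate | C/C=C/C1=CC2=C(CO1)C(=O)[C@](C)(OC(=O)c1c(C)cc(O[Si](C(C)C)(C(C)C)C(C)C)cc1OC)[C@@H](O[Si](CC)(CC)CC)C2
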